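Of the L charged, 85.1% stands as L plus X at the first reading of the delta run, and the missing 14.9% lies close to the 15 mol% of G, so we read it as L held by the catalyst.

| setting | delta | theta | violet | grey | ochre |
|---|---|---|---|---|---|
| L | 0.30 M | 0.30 M | 0.30 M | 0.30 M | 0.30 M |
| E | 0.75 equiv | 3 equiv | 1.50 equiv | 1.50 equiv | 1.50 equiv |
| G | 15 mol% | 15 mol% | 15 mol% | 15 mol% | 15 mol% |
| temperature | 55 °C | 75 °C | 90 °C | 75 °C | 60 °C |
| remark | run made earlier | run made earlier |  |  |  |
| time |  |  | 2.5 h | 2.5 h | 2.5 h |

| run | time / h | X / % | L / % |
|---|---|---|---|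
| delta | 1.00 | 0 | 85.1 |
| delta | 1.33 | 0.6 | 85.3 |
| delta | 2.50 | 0.2 | 84.9 |
| delta | 4.00 | 0.5 | 84.6 |
| delta | 8.00 | 3.1 | 82.2 |
| delta | 12.0 | 6.1 | 78.9 |
| theta | 0.250 | 0.5 | 84.7 |
| theta | 0.833 | 3.9 | 81.2 |
| theta | 1.33 | 7.6 | 77.8 |
| theta | 2.00 | 14.0 | 72.2 |
| theta | 3.00 | 22.1 | 62.9 |
| theta | 4.00 | 31.3 | 54.7 |

(scatter of a reading: 0.3 percentage points)

- which flask leads in amount of X, in percent of the L charged ("all alike" within 1.5 percentage points) (violet / grey / ochre / all alike)
- how much X is there at the end, in percent of the L charged: violet
- how much X is there at the end, in percent of the L charged: grey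
- how much X is there at the end, in percent of the L charged: ochre

- the earlier runs were read with a standard deviation of 0.3 percentage points

While the catalyst keeps that hold, 85.1% is the level X can fill, and we use it as the ceiling for these hours. How fast it fills comes from the theta run. X gains 8.1 points in one hour and 9.2 points in the next, with no sag as L falls from 62.9% to 54.7%. That is zero order in [L], a steady rate, which we read as 0.0920 h⁻¹ as a fraction of the charge. Delta's last readings give 0.00750 h⁻¹.

These runs change E and temperature together, so they cannot separate the two. We assume E does not enter the rate and put the whole gain on temperature. That is our bet.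

Grey then runs at theta's rate. Dividing the ceiling by the rate gives 9.25 h, and this number of hours to reach the ceiling at the steady rate, the fill time, is what we carry. It is longer than 2.5 h, so grey stays on its straight line. Drawn back from the reading at 3.00 h, that line meets zero at a lag of 0.598 h, which gives grey 17.5%.

Violet lies as far above grey as ochre lies below it, 0.750 of the span between delta and theta, so one factor, 6.55, serves both. Violet's fill time becomes 1.41 h, shorter than the time allowed, so we commit to X near the ceiling. Ochre's becomes 60.6 h, far beyond it, which bounds X at 3.51% before any lag is taken off.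

The forecast names violet as leader, with violet 43%, grey 13% and ochre 0.8%, calls the violet figure “very uncertain”, and stands below us on that flask.

The flasks end at violet 72.4%, grey 17.2% and ochre 1.29%, and violet leads.

    Q ⇌ G + X (K = 0.350 M, k = 6.21 h⁻¹, Ea = 115 kJ mol⁻¹, ΔH = −25.0 kJ mol⁻¹)
    J → Q (k = 6.15 h⁻¹, Ea = 108 kJ mol⁻¹)
    L + G ⇌ Z (K = 9.00 M⁻¹, k = 246 M⁻¹ h⁻¹, Ea = 62.0 kJ mol⁻¹, ΔH = −61.0 kJ mol⁻¹)
    E + Z → J (k = 59.6 M⁻¹ h⁻¹, Ea = 59.0 kJ mol⁻¹)
    (constants at 90 °C)

Grey lands near its line of 17.5%, and ochre lies under its bound. Violet, despite a fill time of 1.41 h, stops 13 points below the ceiling with 17% of its L unbound. The neighbour flask, violet with 0.900 equiv of E, reckons the same way with one change: the equations put E into the held forms J and Q, so the level X can fill while that hold stands is the E charge less the 14.9% held, not 85.1%, and at our unchanged rate the fill time shortens in step. It gives 60.0% of X, with 30% of L and 25.4% of its own E left.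

The data were computed with made-up constants; noise was put on by code.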